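The route rests on disconnecting the C3–C4 bond of ring A (drimane numbering). (S)-Carvone supplies ring B, the C5 stereocentre and, in its isopropenyl group, C4 with one geminal methyl; two enolate alkylations set quaternary C10 and attach C1–C3 as an allyl arm, which is oxidised to the aldehyde. The key step is an iron-hydride hydrogen-atom-transfer radical cyclisation: the isopropenyl group becomes the tertiary C4 radical, which adds to the C3 aldehyde, closing ring A and creating the gem-dimethyl quaternary carbon next to the C3 carbinol in one operation. Methylenation and hydroboration at C9, Mitsunobu etherification with umbelliferone, acetylation and allylic oxidation at C6 finish the synthesis.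

Key step: step 4

Remark on the chemistry: atoms are numbered as in drimane (ring A = C1–C5 and C10; ring B = C5–C10; C11 = the OCH2 carbon on C9; C12 = the methyl on C8). CIP descriptors of the bicyclic compounds refer to this numbering, and the SMILES strings are authoritative. Compound 3 is drawn as its major trans epimer; both C6 epimers converge in step 2.

Step 1
Reactants: 1 (S)-(+)-carvone
Product: 3 (5S,6R)-2,6-dimethyl-5-(prop-1-en-2-yl)cyclohex-2-en-1-one (trans-6-methylcarvone), via lithium dienolate of carvone 2 (not isolated)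
Conditions: LiN(iPr)2, THF, −78 °C; then MeI, −78 to 0 °C
Reagents that add atoms: iodomethane CI; lithium diisopropylamide [Li]N(C(C)C)C(C)C (lithium of 2 only)
Why: Kinetic deprotonation at the only sp3 α-carbon (C6 of carvone) and SN2 C-methylation of the cross-conjugated dienolate (enolate alkylation) should give mainly the trans epimer, and this centre is made planar again in step 2.

Step 2
Reactants: 3 trans-6-methylcarvone
Product: 5 (5R,6R)-2,6-dimethyl-5-(prop-1-en-2-yl)-6-(prop-2-en-1-yl)cyclohex-2-en-1-one (allyl trans to isopropenyl), via lithium dienolate of 6-methylcarvone 4 (not isolated)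
Conditions: LiN(iPr)2, THF, −78 to 0 °C; then allyl bromide, DMPU, −78 °C to rt
Reagents that add atoms: allyl bromide C=CCBr; lithium diisopropylamide [Li]N(C(C)C)C(C)C (lithium of 4 only)
Why: Enolate alkylation of the tetrasubstituted dienolate should occur on the face opposite the adjacent isopropenyl group (1,2-induction), which sets the quaternary centre (future C10) with the three-carbon arm trans to isopropenyl and the methyl cis to it.

Step 3
Reactants: 5 allyl ketone
Product: 6 3-[(1R,6R)-1,3-dimethyl-2-oxo-6-(prop-1-en-2-yl)cyclohex-3-en-1-yl]propanal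
Conditions: PdCl2(PhCN)2 (cat.), CuCl2·2H2O (cat.), AgNO2 (cat.), O2 (1 atm), t-BuOH/MeNO2, rt
Reagents that add atoms: dioxygen O=O
Why: The nitrite-modified, aldehyde-selective (anti-Markovnikov) Wacker oxidation should oxidise only the monosubstituted alkene at its terminal carbon, the neighbouring quaternary centre reinforcing terminal selectivity, while the 1,1-disubstituted alkene and the enone stay inert.

Step 4
Reactants: 6 keto aldehyde
Product: 7 (3R,5R,10R)-3-hydroxy-11-nordrim-7-en-9-one [(4aR,6R,8aR)-6-hydroxy-2,5,5,8a-tetramethyl-4a,5,6,7,8,8a-hexahydronaphthalen-1(4H)-one]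
Conditions: Fe(acac)3 (0.3 equiv), PhSiH3, EtOH, 60 °C
Reagents that add atoms: none
Why: Fe(acac)3 and PhSiH3 generate an iron hydride that transfers a hydrogen atom to the terminal CH2 of the isopropenyl group (Markovnikov HAT), giving the tertiary C4 radical, which adds to the C3 aldehyde carbon and forms the C3–C4 bond, after which the alkoxy radical is reduced by divalent iron and protonated by ethanol, making the closure irreversible and regenerating trivalent iron. The closest known reaction type is the iron-catalysed HAT-initiated reductive radical cyclisation of alkene-tethered carbonyl compounds (Mukaiyama-type MHAT chemistry). Ring A closes in a 6-exo-trig mode onto the C=O bond through a chair transition state in which the C10 arm and the C5 radical centre are trans-diequatorial on ring B, so the decalin is trans-fused with C5 and C10 unchanged. The only new stereocentre, C3, is controlled by this chair: the aldehyde oxygen should take the pseudo-equatorial position, away from the axial hydrogens on C1 and C5, which places the hydroxyl equatorial and cis to the C10 methyl. The step needs chemoselective HAT to the electron-rich 1,1-disubstituted alkene over the electron-poor enone alkene and cyclisation faster than reduction of the radical; the enone cannot trap the C4 radical because only three- or four-membered rings would result, and the aldehyde is held six atoms away on the trans-disposed arm.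

Step 5
Reactants: 7 hydroxy enone
Product: 8 (3R,5S,10R)-drima-7,9(11)-dien-3-ol
Conditions: Ph3PCH3Br, KOtBu (excess), toluene, 0 to 90 °C
Reagents that add atoms: methyltriphenylphosphonium bromide C[P+](c1ccccc1)(c1ccccc1)c1ccccc1.[Br-]
Why: Wittig methylenation with excess salt-tolerant ylide in hot toluene is the standard answer to hindered ketones; the C3 hydroxyl is carried as its alkoxide and no stereocentre is touched.

Step 6
Reactants: 8 diene alcohol
Product: 10 (3R,5S,9R,10R)-drim-7-ene-3,11-diol, via B-(3-hydroxydrim-7-en-11-yl)-9-BBN 9 (not isolated)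
Conditions: 9-BBN (excess), THF, 0 °C to rt; then NaOH, H2O2, 0 °C to rt
Reagents that add atoms: 9-borabicyclo[3.3.1]nonane [H]B1C2CCCC1CCC2 (boron of 9 only); hydrogen peroxide OO
Why: Hydroboration–oxidation should place boron on the terminal C11 of the exocyclic alkene and deliver hydrogen to C9 from the face opposite the axial C10 methyl, giving C9–H anti to that methyl (C11 equatorial) and leaving the hindered trisubstituted C7=C8 bond untouched.

Step 7
Reactants: 10 drim-7-ene-3,11-diol; 11 umbelliferone
Product: 12 7-{[(3R,5S,9R,10R)-3-hydroxydrim-7-en-11-yl]oxy}-2H-chromen-2-one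
Conditions: PPh3, DIAD, THF, 0 °C to rt
Reagents that add atoms: none
Why: The Mitsunobu etherification should activate only the primary C11 hydroxyl, because the secondary C3 hydroxyl is flanked by the gem-dimethyl carbon, and the acidic phenol of umbelliferone is a good pronucleophile; no stereocentre is involved.

Step 8
Reactants: 12 hydroxy ether
Product: 13 7-{[(3R,5S,9R,10R)-3-acetoxydrim-7-en-11-yl]oxy}-2H-chromen-2-one
Conditions: Ac2O, DMAP (cat.), pyridine, CH2Cl2, rt
Reagents that add atoms: acetic anhydride CC(=O)OC(C)=O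
Why: DMAP-catalysed acylation should esterify the hindered equatorial C3 alcohol with retention.

Step 9
Reactants: 13 acetate
Product: 14 7-{[(3R,5S,9R,10S)-3-acetoxy-6-oxodrim-7-en-11-yl]oxy}-2H-chromen-2-one (target)
Conditions: CrO3, 3,5-dimethylpyrazole, CH2Cl2, −20 °C
Reagents that add atoms: chromium trioxide O=[Cr](=O)=O
Why: Allylic oxidation with the CrO3–3,5-dimethylpyrazole complex should attack the ring methylene C6 next to the CH terminus of the trisubstituted alkene (the pattern known from 5-ene steroids to 7-ketones and 12-ene triterpenoids to 11-ketones) under non-basic conditions that avoid vinylogous elimination of the aryloxide; C5 stays in the favoured trans-fused configuration.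

Compound list
1 | (S)-(+)-carvone, (5S)-2-methyl-5-(prop-1-en-2-yl)cyclohex-2-en-1-one | CC1=CC[C@@H](CC1=O)C(C)=C | starting material
2 | lithium dienolate of carvone (O-lithio, C1=C6; not isolated) | [Li]OC1=C[C@@H](C(C)=C)CC=C1C | intermediate
3 | (5S,6R)-2,6-dimethyl-5-(prop-1-en-2-yl)cyclohex-2-en-1-one (trans-6-methylcarvone, major epimer) | C[C@H]1C(=O)C(C)=CC[C@@H]1C(C)=C | intermediate
4 | lithium dienolate of 6-methylcarvone (not isolated) | [Li]OC1=C(C)[C@@H](C(C)=C)CC=C1C | intermediate
5 | (5R,6R)-2,6-dimethyl-5-(prop-1-en-2-yl)-6-(prop-2-en-1-yl)cyclohex-2-en-1-one (allyl trans to isopropenyl) | C=CC[C@@]1(C)C(=O)C(C)=CC[C@@H]1C(C)=C | intermediate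
6 | 3-[(1R,6R)-1,3-dimethyl-2-oxo-6-(prop-1-en-2-yl)cyclohex-3-en-1-yl]propanal | O=CCC[C@@]1(C)C(=O)C(C)=CC[C@@H]1C(C)=C | intermediate
7 | (3R,5R,10R)-3-hydroxy-11-nordrim-7-en-9-one (trans-fused; 3-OH equatorial, cis to the C10 methyl) | O[C@@H]1CC[C@@]2(C)C(=O)C(C)=CC[C@@H]2C1(C)C | intermediate
8 | (3R,5S,10R)-drima-7,9(11)-dien-3-ol | O[C@@H]1CC[C@@]2(C)C(=C)C(C)=CC[C@@H]2C1(C)C | intermediate
9 | B-[(3R,5S,9R,10S)-3-hydroxydrim-7-en-11-yl]-9-borabicyclo[3.3.1]nonane (not isolated) | O[C@@H]1CC[C@@]2(C)[C@H](CB3C4CCCC3CCC4)C(C)=CC[C@@H]2C1(C)C | intermediate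
10 | (3R,5S,9R,10R)-drim-7-ene-3,11-diol | O[C@@H]1CC[C@@]2(C)[C@H](CO)C(C)=CC[C@@H]2C1(C)C | intermediate
11 | umbelliferone (7-hydroxy-2H-chromen-2-one) | Oc1ccc2ccc(=O)oc2c1 | starting material
12 | 7-{[(3R,5S,9R,10R)-3-hydroxydrim-7-en-11-yl]oxy}-2H-chromen-2-one | O[C@@H]1CC[C@@]2(C)[C@H](COc3ccc4ccc(=O)oc4c3)C(C)=CC[C@@H]2C1(C)C | intermediate
13 | 7-{[(3R,5S,9R,10R)-3-acetoxydrim-7-en-11-yl]oxy}-2H-chromen-2-one | CC(=O)O[C@@H]1CC[C@@]2(C)[C@H](COc3ccc4ccc(=O)oc4c3)C(C)=CC[C@@H]2C1(C)C | intermediate
14 | 7-{[(3R,5S,9R,10S)-3-acetoxy-6-oxodrim-7-en-11-yl]oxy}-2H-chromen-2-one | CC(=O)O[C@@H]1CC[C@@]2(C)[C@H](COc3ccc4ccc(=O)oc4c3)C(C)=CC(=O)[C@@H]2C1(C)C | target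

Total step count: 9. Longest linear sequence: 9 steps, from (S)-carvone; umbelliferone is used as purchased.

Steps most likely to fail

1. Step 4 (key step). The tertiary C4 radical may be reduced before it cyclises (net hydrogenation of the isopropenyl group), the alkoxy radical may reopen by β-scission, and the two faces of the aldehyde may be poorly differentiated at C3. The fallback sets out from 6 and returns at 7; ring A is still the only ring closed. Aldehyde 6 would be converted with I2 and aqueous NH3 in THF into 3-[(1R,6R)-1,3-dimethyl-2-oxo-6-(prop-1-en-2-yl)cyclohex-3-en-1-yl]propanenitrile F1. The same Fe(acac)3/PhSiH3 conditions in EtOH should then add the C4 radical to the nitrile carbon (the known HAT-initiated alkene–nitrile cyclisation, whose iminyl radical does not reopen), giving the ring A ketimine 3-imino-11-nordrim-7-en-9-one F2, not isolated. Acidic work-up should hydrolyse it to 11-nordrim-7-ene-3,9-dione F3. NaBH4 in MeOH at −20 °C should reduce the saturated C3 ketone ahead of the hindered conjugated C9 ketone, with axial hydride delivery, to give the equatorial alcohol 7.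

2. Step 9. Hydrogen abstraction at the tertiary allylic C9–H or at the C8 methyl group may compete with C6, giving transposed enones or over-oxidation on the most advanced material. The fallback sets out from 7 and returns at 14. It installs the C6 oxygen while C6 is the only enolisable, doubly activated γ-methylene of the C9 enone:
- Acetylation of 7 (Ac2O, DMAP, pyridine) would give 3-acetoxy-11-nordrim-7-en-9-one F4.
- γ-Oxidation (Pd(OH)2 on carbon, t-BuOOH, K2CO3, CH2Cl2) would give the ene-dione 3-acetoxy-11-nordrim-7-ene-6,9-dione F5.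
- Luche reduction (NaBH4, CeCl3·7H2O, MeOH, −78 °C) at the less hindered C6 carbonyl would give 3-acetoxy-6-hydroxy-11-nordrim-7-en-9-one F6.
- Lombardo-type methylenation (Zn, CH2Br2, TiCl4, THF) would give 3-acetoxydrima-7,9(11)-dien-6-ol F7.
- Hydroboration–oxidation (9-BBN; then NaBO3·4H2O) would give 3-acetoxydrim-7-ene-6,11-diol F8.
- Mitsunobu coupling of the primary hydroxyl with 11 (PPh3, DIAD) would give 7-[(3-acetoxy-6-hydroxydrim-7-en-11-yl)oxy]-2H-chromen-2-one F9.
- MnO2 in CH2Cl2 would oxidise the allylic C6 alcohol to 14.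

3. Step 5. The basic ylide may deprotonate the hindered enone at the γ-position (C6) instead of adding to the carbonyl flanked by quaternary C10 and the C8 methyl, stalling conversion or deconjugating the alkene. The fallback sets out from 7 and returns at 8. It is a two-stage Peterson olefination: Me3SiCH2Li with anhydrous CeCl3 in THF at −78 °C (a small, weakly basic nucleophile) would add 1,2 to give the β-hydroxysilane 9-[(trimethylsilyl)methyl]-11-nordrim-7-ene-3,9-diol F10. KH in THF would then trigger syn-elimination to diene 8.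

Further compounds
F1 | step 4 | 3-[(1R,6R)-1,3-dimethyl-2-oxo-6-(prop-1-en-2-yl)cyclohex-3-en-1-yl]propanenitrile | N#CCC[C@@]1(C)C(=O)C(C)=CC[C@@H]1C(C)=C
F2 | step 4 | 3-imino-11-nordrim-7-en-9-one (ring A ketimine, not isolated) | N=C1CC[C@@]2(C)C(=O)C(C)=CC[C@@H]2C1(C)C
F3 | step 4 | 11-nordrim-7-ene-3,9-dione | O=C1CC[C@@]2(C)C(=O)C(C)=CC[C@@H]2C1(C)C
F4 | step 9 | 3-acetoxy-11-nordrim-7-en-9-one | CC(=O)O[C@@H]1CC[C@@]2(C)C(=O)C(C)=CC[C@@H]2C1(C)C
F5 | step 9 | 3-acetoxy-11-nordrim-7-ene-6,9-dione | CC(=O)O[C@@H]1CC[C@@]2(C)C(=O)C(C)=CC(=O)[C@@H]2C1(C)C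
F6 | step 9 | 3-acetoxy-6-hydroxy-11-nordrim-7-en-9-one (either C6 epimer) | CC(=O)O[C@@H]1CC[C@@]2(C)C(=O)C(C)=CC(O)[C@@H]2C1(C)C
F7 | step 9 | 3-acetoxydrima-7,9(11)-dien-6-ol (either C6 epimer) | CC(=O)O[C@@H]1CC[C@@]2(C)C(=C)C(C)=CC(O)[C@@H]2C1(C)C
F8 | step 9 | 3-acetoxydrim-7-ene-6,11-diol (either C6 epimer) | CC(=O)O[C@@H]1CC[C@@]2(C)[C@H](CO)C(C)=CC(O)[C@@H]2C1(C)C
F9 | step 9 | 7-[(3-acetoxy-6-hydroxydrim-7-en-11-yl)oxy]-2H-chromen-2-one (either C6 epimer) | CC(=O)O[C@@H]1CC[C@@]2(C)[C@H](COc3ccc4ccc(=O)oc4c3)C(C)=CC(O)[C@@H]2C1(C)C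
F10 | step 5 | 9-[(trimethylsilyl)methyl]-11-nordrim-7-ene-3,9-diol (either C9 epimer) | O[C@@H]1CC[C@@]2(C)C(O)(C[Si](C)(C)C)C(C)=CC[C@@H]2C1(C)C
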